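**Retrosynthetic overview**
1. The target is an isoflavone. Rings A and B are bought as arenes; only ring C (the pyranone) is built.
2. The route rests on O5 and O7 of ring A being ortho and para to the C4 carbonyl, with O1 also ortho to it. Ring A can therefore enter as a 2,4,6-trifluorobenzoyl unit: one ortho fluoride is the leaving group for O1–C8a, and the fluorides left at C5 and C7 are latent hydroxyls.
3. Key disconnection: C3–C4 by C-acylation of the morpholine enamine of the ring-B arylacetaldehyde, then O1–C8a by intramolecular SNAr of the derived hydroxymethylene ketone (Grohe-type cycloacylation).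
4. The enamine comes from homovanillic acid: ester, ortho-prenylation (propargyl ether, Lindlar, Claisen), O-allyl protection, DIBAL-H, morpholine.
5. Endgame: both C–F bonds are turned into allyl ethers with sodium allyloxide, so that no phenoxide forms to shut down the second exchange; one Pd(0) step then frees all three phenols.

Key step: step 8

Remark on the chemistry: the target has no stereocentre and is achiral, so a single enantiomer makes no demand on the route. The only stereo-element on the way is the E geometry of enamine 11, which disappears in the key step. The 4'-hydroxyl is carried as an allyl ether so that the final deprotection is neutral and removes it together with the ring-A allyl ethers.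

**Step 1**
Reactants: 1 homovanillic acid
Product: 2 methyl homovanillate
Conditions: MeOH, H2SO4 (cat.), reflux
Reagents that add atoms: methanol, CO
Why: Fischer esterification of the aliphatic acid should leave the phenol untouched.

**Step 2**
Reactants: 2 methyl homovanillate; 3 3-chloro-3-methylbut-1-yne
Product: 4 1,1-dimethylpropargyl aryl ether of methyl homovanillate
Conditions: 3, DBU, CuCl2·2H2O (cat.), MeCN, 0 °C → rt
Reagents that add atoms: none
Why: Copper-catalysed O-alkylation of a phenol with a tertiary propargylic chloride should give the tertiary propargyl ether, and DBU is too weak to enolise the arylacetate.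

**Step 3**
Reactants: 4 1,1-dimethylpropargyl aryl ether
Product: 5 1,1-dimethylallyl aryl ether
Conditions: H2 (1 atm), Lindlar catalyst, quinoline, EtOAc, rt
Reagents that add atoms: none
Why: Lindlar semi-hydrogenation of a terminal alkyne should stop at the alkene and not touch the ester or the aryl ether.

**Step 4**
Reactants: 5 1,1-dimethylallyl aryl ether
Product: 7 methyl 2-[4-hydroxy-3-methoxy-5-(3-methylbut-2-en-1-yl)phenyl]acetate, via ortho-dienone 6 (not isolated)
Conditions: PhNEt2, 130 °C
Reagents that add atoms: none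
Why: Aromatic Claisen rearrangement ([3,3]) to the only free ortho carbon (C5) inverts the allyl unit to the linear prenyl group and dienone 6 tautomerises to the phenol, whereas migration to the methoxy-bearing ortho carbon or on to the blocked para carbon cannot rearomatise and reverts.

**Step 5**
Reactants: 7 prenylated phenol ester
Product: 8 methyl 2-[3-methoxy-5-(3-methylbut-2-en-1-yl)-4-(prop-2-en-1-yloxy)phenyl]acetate
Conditions: allyl bromide, K2CO3, DMF, 50 °C
Reagents that add atoms: allyl bromide, C=CCBr
Why: Williamson O-alkylation of the phenoxide should give the allyl ether, which tolerates hydride, carbonate and alkoxide and is later removed under neutral Pd(0) conditions.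

**Step 6**
Reactants: 8 O-allyl ester
Product: 9 2-[3-methoxy-5-(3-methylbut-2-en-1-yl)-4-(prop-2-en-1-yloxy)phenyl]acetaldehyde
Conditions: DIBAL-H (1.1 equiv), CH2Cl2, −78 °C; MeOH, then aq. Rochelle salt; used crude
Reagents that add atoms: none
Why: Partial reduction of the ester with DIBAL-H at low temperature should stop at the aluminium hemiacetal, which gives the aldehyde on work-up.

**Step 7**
Reactants: 9 arylacetaldehyde; 10 morpholine
Product: 11 (E)-4-{2-[3-methoxy-5-(3-methylbut-2-en-1-yl)-4-(prop-2-en-1-yloxy)phenyl]ethenyl}morpholine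
Conditions: morpholine (1.1 equiv), 4 Å MS, toluene, 0 °C → rt; filtered, concentrated, used crude
Reagents that add atoms: none
Why: Enamine condensation of an arylacetaldehyde with a secondary amine should give the aryl-conjugated E enamine as the thermodynamic product once water is removed.

**Step 8**
Reactants: 11 morpholine enamine; 12 2,4,6-trifluorobenzoyl chloride
Product: 15 5,7-difluoro-3-[3-methoxy-5-(3-methylbut-2-en-1-yl)-4-(prop-2-en-1-yloxy)phenyl]chromen-4-one, via morpholino enaminone 13 (not isolated), via hydroxymethylene ketone 14 (not isolated)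
Conditions: (i) 12, Et3N, toluene, 0 → 50 °C; (ii) 1 M aq. HCl, THF, rt, aqueous wash; (iii) K2CO3, DMF, rt → 50 °C
Reagents that add atoms: water, O
Why: The β-carbon of enamine 11 attacks acid chloride 12 by addition–elimination and Et3N deprotonates the iminium ion to the vinylogous amide 13, which forms C3–C4. Dilute aqueous acid hydrolyses 13 to the chelated hydroxymethylene ketone 14, the water oxygen becoming O1 and morpholine leaving in the aqueous wash. With K2CO3 in DMF the enolate oxygen adds to an ortho C–F carbon activated by the adjacent ketone and the two other fluorides, and fluoride leaves from the Meisenheimer complex, so ring C closes as a six-membered ring by intramolecular SNAr (formally 6-exo-trig), forming O1–C8a. This is the Grohe cycloacylation known from quinolone and chromone synthesis, in which an enamine is C-acylated by a 2-fluorobenzoyl chloride and the ring is closed by fluoride displacement. No stereocentre is formed; the two ortho fluorides are equivalent, so there is no regiochemical question, and the surviving fluorides sit at C5 and C7, still ortho and para to C4=O. The selectivity needed is O-arylation within the molecule over amine attack at the para fluoride, and it is secured by washing out morpholine before any base is added.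

**Step 9**
Reactants: 15 5,7-difluoroisoflavone
Product: 17 5,7-bis(prop-2-en-1-yloxy)-3-[3-methoxy-5-(3-methylbut-2-en-1-yl)-4-(prop-2-en-1-yloxy)phenyl]chromen-4-one, via 7-allyloxy-5-fluoroisoflavone 16 (not isolated)
Conditions: allyl alcohol (3 equiv), NaH (2.5 equiv), THF–DMF, 0 → 50 °C; aq. NH4Cl
Reagents that add atoms: allyl alcohol, C=CCO
Why: Twofold SNAr by sodium allyloxide at the C–F carbons para and ortho to the C4 carbonyl should go to completion because the first allyloxy group is meta to the remaining fluoride and stays a neutral ether, unlike a hydroxide surrogate that unmasks in the flask to a deactivating phenoxide (the regioisomeric 5-allyloxy-7-fluoro mono-ether would converge on the same product).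

**Step 10**
Reactants: 17 tris(allyl) ether
Product: 18 2'-deoxypiscerythrone, 5,7-dihydroxy-3-[4-hydroxy-3-methoxy-5-(3-methylbut-2-en-1-yl)phenyl]chromen-4-one
Conditions: Pd(PPh3)4 (5 mol %), morpholine (10 equiv), THF, rt; dilute aq. HCl work-up
Reagents that add atoms: none
Why: Pd(0)-catalysed deallylation (Tsuji–Trost type) ionises each aryl allyl ether to a π-allyl complex that morpholine traps, while the prenyl group carries no leaving group and stays intact, and the absence of acid avoids chroman formation between the 4'-hydroxyl and the prenyl group.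

**Compound list**
1 | homovanillic acid, 2-(4-hydroxy-3-methoxyphenyl)acetic acid | COc1cc(CC(=O)O)ccc1O | starting material
2 | methyl 2-(4-hydroxy-3-methoxyphenyl)acetate (methyl homovanillate) | COC(=O)Cc1ccc(O)c(OC)c1 | intermediate
3 | 3-chloro-3-methylbut-1-yne | CC(C)(Cl)C#C | starting material
4 | methyl 2-[3-methoxy-4-(2-methylbut-3-yn-2-yloxy)phenyl]acetate | COC(=O)Cc1ccc(OC(C)(C)C#C)c(OC)c1 | intermediate
5 | methyl 2-[3-methoxy-4-(2-methylbut-3-en-2-yloxy)phenyl]acetate | COC(=O)Cc1ccc(OC(C)(C)C=C)c(OC)c1 | intermediate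
6 | methyl 2-[5-methoxy-3-(3-methylbut-2-en-1-yl)-4-oxocyclohexa-1,5-dien-1-yl]acetate (racemic Claisen dienone) | COC(=O)CC1=CC(CC=C(C)C)C(=O)C(OC)=C1 | intermediate (not isolated)
7 | methyl 2-[4-hydroxy-3-methoxy-5-(3-methylbut-2-en-1-yl)phenyl]acetate | COC(=O)Cc1cc(OC)c(O)c(CC=C(C)C)c1 | intermediate
8 | methyl 2-[3-methoxy-5-(3-methylbut-2-en-1-yl)-4-(prop-2-en-1-yloxy)phenyl]acetate | COC(=O)Cc1cc(OC)c(OCC=C)c(CC=C(C)C)c1 | intermediate
9 | 2-[3-methoxy-5-(3-methylbut-2-en-1-yl)-4-(prop-2-en-1-yloxy)phenyl]acetaldehyde | O=CCc1cc(OC)c(OCC=C)c(CC=C(C)C)c1 | intermediate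
10 | morpholine | C1COCCN1 | starting material
11 | (E)-4-{2-[3-methoxy-5-(3-methylbut-2-en-1-yl)-4-(prop-2-en-1-yloxy)phenyl]ethenyl}morpholine | C=CCOc1c(OC)cc(/C=C/N2CCOCC2)cc1CC=C(C)C | intermediate
12 | 2,4,6-trifluorobenzoyl chloride | O=C(Cl)c1c(F)cc(F)cc1F | starting material
13 | 2-[3-methoxy-5-(3-methylbut-2-en-1-yl)-4-(prop-2-en-1-yloxy)phenyl]-3-(morpholin-4-yl)-1-(2,4,6-trifluorophenyl)prop-2-en-1-one (push–pull alkene, geometry not fixed) | O=C(c1c(F)cc(F)cc1F)C(=CN1CCOCC1)c1cc(OC)c(OCC=C)c(CC=C(C)C)c1 | intermediate (not isolated)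
14 | (Z)-3-hydroxy-2-[3-methoxy-5-(3-methylbut-2-en-1-yl)-4-(prop-2-en-1-yloxy)phenyl]-1-(2,4,6-trifluorophenyl)prop-2-en-1-one (chelated enol of the formyl ketone) | O/C=C(\C(=O)c1c(F)cc(F)cc1F)c1cc(OC)c(OCC=C)c(CC=C(C)C)c1 | intermediate (not isolated)
15 | 5,7-difluoro-3-[3-methoxy-5-(3-methylbut-2-en-1-yl)-4-(prop-2-en-1-yloxy)phenyl]chromen-4-one | C=CCOc1c(OC)cc(-c2coc3cc(F)cc(F)c3c2=O)cc1CC=C(C)C | intermediate
16 | 5-fluoro-3-[3-methoxy-5-(3-methylbut-2-en-1-yl)-4-(prop-2-en-1-yloxy)phenyl]-7-(prop-2-en-1-yloxy)chromen-4-one | C=CCOc1cc(F)c2c(c1)occ(-c1cc(OC)c(OCC=C)c(CC=C(C)C)c1)c2=O | intermediate (not isolated)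
17 | 3-[3-methoxy-5-(3-methylbut-2-en-1-yl)-4-(prop-2-en-1-yloxy)phenyl]-5,7-bis(prop-2-en-1-yloxy)chromen-4-one | C=CCOc1cc(OCC=C)c2c(c1)occ(-c1cc(OC)c(OCC=C)c(CC=C(C)C)c1)c2=O | intermediate
18 | 2'-deoxypiscerythrone, 5,7-dihydroxy-3-[4-hydroxy-3-methoxy-5-(3-methylbut-2-en-1-yl)phenyl]chromen-4-one | COc1cc(-c2coc3cc(O)cc(O)c3c2=O)cc(CC=C(C)C)c1O | target

**Step count**
Total steps: 10. Longest linear sequence: 10 steps (1 → 18).

**Steps most likely to fail**

Step 8. The process at risk is slow C-acylation of the β-aryl enamine by the di-ortho-substituted acid chloride, so that hydrolysis of 11 back to 9, or later loss of the formyl carbon from 14 under base, takes over. The fallback sets out from aldehyde 9 and comes back at 15, making C3–C4 by carbonyl addition instead. 1,3,5-Trifluorobenzene is lithiated (n-BuLi, THF, −78 °C) to 2,4,6-trifluorophenyllithium F1, which adds to 9 and after a water quench should give racemic 2-[3-methoxy-5-(3-methylbut-2-en-1-yl)-4-(prop-2-en-1-yloxy)phenyl]-1-(2,4,6-trifluorophenyl)ethanol F2. Dess–Martin oxidation would give the deoxybenzoin 2-[3-methoxy-5-(3-methylbut-2-en-1-yl)-4-(prop-2-en-1-yloxy)phenyl]-1-(2,4,6-trifluorophenyl)ethanone F3. Condensation with DMF dimethyl acetal (toluene, 80 °C) installs C2 as 3-(dimethylamino)-2-[3-methoxy-5-(3-methylbut-2-en-1-yl)-4-(prop-2-en-1-yloxy)phenyl]-1-(2,4,6-trifluorophenyl)prop-2-en-1-one F4. Hydrolysis (1 M HCl, THF) then gives 14, and K2CO3 in DMF closes it to 15 as in step 8.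

Step 9. The process at risk is stalling of the second fluoride exchange once the first allyloxy group donates into the C4 carbonyl, with prolonged heating inviting allyloxide addition at C2 and opening of the pyranone. The fallback sets out from enamine 11 and comes back at 17; ring A is brought in already oxygenated and only one fluoride is kept as the leaving group for ring closure. Commercial 5-fluororesorcinol is bis-allylated (allyl bromide, K2CO3, DMF) to 1-fluoro-3,5-bis(prop-2-en-1-yloxy)benzene F5. Vilsmeier–Haack formylation (POCl3, DMF) ortho to fluorine and para to one ether should give 2-fluoro-4,6-bis(prop-2-en-1-yloxy)benzaldehyde F6. Pinnick oxidation (NaClO2, NaH2PO4, 2-methylbut-2-ene) gives 2-fluoro-4,6-bis(prop-2-en-1-yloxy)benzoic acid F7, and oxalyl chloride with catalytic DMF gives 2-fluoro-4,6-bis(prop-2-en-1-yloxy)benzoyl chloride F8. Enamine 11 is acylated with F8 under the conditions of step 8 to 1-[2-fluoro-4,6-bis(prop-2-en-1-yloxy)phenyl]-2-[3-methoxy-5-(3-methylbut-2-en-1-yl)-4-(prop-2-en-1-yloxy)phenyl]-3-(morpholin-4-yl)prop-2-en-1-one F9. Hydrolysis gives (Z)-1-[2-fluoro-4,6-bis(prop-2-en-1-yloxy)phenyl]-3-hydroxy-2-[3-methoxy-5-(3-methylbut-2-en-1-yl)-4-(prop-2-en-1-yloxy)phenyl]prop-2-en-1-one F10, which K2CO3 in DMF at 80 °C should close to 17 by displacement of the single fluoride.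

Step 6. The process at risk is over-reduction to the primary alcohol, or aldol self-condensation of the enolisable arylacetaldehyde during the aluminium work-up. The fallback sets out from ester 8 and comes back at 9. Full reduction with LiAlH4 (THF, 0 °C) gives 2-[3-methoxy-5-(3-methylbut-2-en-1-yl)-4-(prop-2-en-1-yloxy)phenyl]ethanol F11. Dess–Martin oxidation (NaHCO3, CH2Cl2, 0 °C) then gives 9, used at once in step 7.

**Further compounds**
F1 | step 8 | 2,4,6-trifluorophenyllithium | [Li]c1c(F)cc(F)cc1F
F2 | step 8 | 2-[3-methoxy-5-(3-methylbut-2-en-1-yl)-4-(prop-2-en-1-yloxy)phenyl]-1-(2,4,6-trifluorophenyl)ethanol (racemic) | OC(Cc1cc(OC)c(OCC=C)c(CC=C(C)C)c1)c1c(F)cc(F)cc1F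
F3 | step 8 | 2-[3-methoxy-5-(3-methylbut-2-en-1-yl)-4-(prop-2-en-1-yloxy)phenyl]-1-(2,4,6-trifluorophenyl)ethanone | O=C(Cc1cc(OC)c(OCC=C)c(CC=C(C)C)c1)c1c(F)cc(F)cc1F
F4 | step 8 | 3-(dimethylamino)-2-[3-methoxy-5-(3-methylbut-2-en-1-yl)-4-(prop-2-en-1-yloxy)phenyl]-1-(2,4,6-trifluorophenyl)prop-2-en-1-one (geometry not fixed) | CN(C)C=C(C(=O)c1c(F)cc(F)cc1F)c1cc(OC)c(OCC=C)c(CC=C(C)C)c1
F5 | step 9 | 1-fluoro-3,5-bis(prop-2-en-1-yloxy)benzene | C=CCOc1cc(F)cc(OCC=C)c1
F6 | step 9 | 2-fluoro-4,6-bis(prop-2-en-1-yloxy)benzaldehyde | O=Cc1c(F)cc(OCC=C)cc1OCC=C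
F7 | step 9 | 2-fluoro-4,6-bis(prop-2-en-1-yloxy)benzoic acid | OC(=O)c1c(F)cc(OCC=C)cc1OCC=C
F8 | step 9 | 2-fluoro-4,6-bis(prop-2-en-1-yloxy)benzoyl chloride | O=C(Cl)c1c(F)cc(OCC=C)cc1OCC=C
F9 | step 9 | 1-[2-fluoro-4,6-bis(prop-2-en-1-yloxy)phenyl]-2-[3-methoxy-5-(3-methylbut-2-en-1-yl)-4-(prop-2-en-1-yloxy)phenyl]-3-(morpholin-4-yl)prop-2-en-1-one (geometry not fixed) | O=C(c1c(F)cc(OCC=C)cc1OCC=C)C(=CN1CCOCC1)c1cc(OC)c(OCC=C)c(CC=C(C)C)c1
F10 | step 9 | (Z)-1-[2-fluoro-4,6-bis(prop-2-en-1-yloxy)phenyl]-3-hydroxy-2-[3-methoxy-5-(3-methylbut-2-en-1-yl)-4-(prop-2-en-1-yloxy)phenyl]prop-2-en-1-one | O/C=C(\C(=O)c1c(F)cc(OCC=C)cc1OCC=C)c1cc(OC)c(OCC=C)c(CC=C(C)C)c1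
F11 | step 6 | 2-[3-methoxy-5-(3-methylbut-2-en-1-yl)-4-(prop-2-en-1-yloxy)phenyl]ethanol | OCCc1cc(OC)c(OCC=C)c(CC=C(C)C)c1
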